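In a one-step world starting material turns into open intermediate and stays there, so its fraction climbs for as long as the flask runs; this scheme also clears it, and what matters is where making and clearing cross.

    open intermediate + capture agent → trapped intermediate (k1 = 0.19 /M/s)
    free catalyst + open intermediate → free catalyst + target (k2 = 16 /M/s)
    starting material → open intermediate (k3 = 0.033 /s)
    starting material + free catalyst → spent catalyst (k4 = 0.64 /M/s)

all flasks: capture agent 0.980 mM; free catalyst 3.1 mol%

|  | starting material | remark | time |
|---|---|---|---|
| Thursday's | 0.049 M | one stirred flow tank at steady state, fed with the mixture as stated, mean residence time 500 s |  |
| Wednesday's | 0.049 M (fed, over 40.0 s) | all but starting material at the start; starting material goes in evenly over 40.0 s, the run ends at 50 s | 50 s |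
| Tuesday's | 0.049 M | a single well-mixed tank run continuously and read at steady state, 50 s in it on average |  |
| Friday's | 0.049 M | a closed flask charged with all of it at once and left for 50 s | 50 s |

- the stated concentrations are those of everything mixed, before any reaction; amounts are the same in each set-up
- the feed brings no volume worth counting
- run time (Wednesday's): 50 s

* the set-up with the highest amount of open intermediate at the outlet or at the end, in percent of the starting material put in ("none" if the first two lie within 2 percentage points) (Thursday's / Wednesday's / Tuesday's / Friday's / none)
* amount of open intermediate at the outlet or at the end, in percent of the starting material put in, Thursday's
* amount of open intermediate at the outlet or at the end, in percent of the starting material put in, Wednesday's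
* amount of open intermediate at the outlet or at the end, in percent of the starting material put in, Tuesday's
* amount of open intermediate at the outlet or at the end, in percent of the starting material put in, Friday's

I work in fractions of the charge: a is starting material left, i is open intermediate, f is the free share of the catalyst. Making goes as 0.033 /s times a. Clearing by whole catalyst is pseudo-first-order with constant 0.0243 /s, scaled by f. Their quotient, 1.36, I call the crossing ratio: open intermediate stops rising where i equals the ratio times a over f.

Now the settings. In Friday's flask the capture agent, at its charged concentration, clears open intermediate with a half-life of 62 min, much longer than the 50 s run, so I drop it. The opening step uses starting material 34 times faster at the start than the catalyst's loss does, so a simply decays at the opening constant, and ln f is 0.950 times minus the share of starting material gone.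

Next, time. With whole catalyst the peak of two first-order steps comes at 35.2 s, earlier than the 50 s end, and shrinking f delays it, so Friday's flask should end near its crossing. There a is 19.2% and f is 46.4%, and I commit to 56.3%. Then the feed: in Wednesday's flask the average portion of starting material has 30.0 s in the flask rather than 50 s, so I place it below Friday's. Last, the tank: outflow joins the clearing, so f in the rule becomes f plus 1 over the clearing constant times the residence time. That gives 35.3% for Tuesday's and 12.7% for Thursday's.

The forecast names Friday's, with 52.2% there, 43.5% for Wednesday's, 34.7% for Tuesday's and 12.4% for Thursday's, saying “it builds up as a mid-course maximum”. My Friday's figure, the crossing value, stands higher than the forecast's.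

The simulation gives Friday's first at 52.3%, then Wednesday's 43.5%, Tuesday's 34.7% and Thursday's 12.4%. In Friday's flask at 50.0 s, open intermediate is still made 1.02 times as fast as it is used up. The crossing ratio with the readings of 18.6% starting material and 46.9% free catalyst puts the crossing value at 53.9%, a little above what the flask holds.

Friday's flask with 5.3 mol% of catalyst has a crossing ratio of 0.794, smaller than Friday's own, which lowers the crossing value to 32.9%. With whole catalyst its peak comes at 26.9 s, earlier than 35.2 s, so I expect it past the crossing and above that value. It ends at 39.5%.

All constants belong to no real substance; the result is computed.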